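## Retrosynthetic overview

1. Target 15 ⇒ acyclic (2E,6Z)-farnesane-type iodo enal 13. Both rings close in the last flask in the biosynthetic order: first the C6–C7 bond (the ten-membered carbocycle, the bond a germacrene cyclase makes from a farnesyl chain), then O6–C12 lactonisation.
2. 13 ⇒ ynoate 10 (iodide-triggered aldol with CH2O puts iodine on C7 and adds C13) ⇒ terminal alkyne 9 (CO/MeOH adds C12).
3. 9 ⇒ lactol 7 + allenyl boronate (adds C8, C7, C11 and sets C9).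
4. 7 ⇒ dihydropyranone 6, a temporary ring used only to lock the Z C1=C10 olefin (RCM) ⇒ enal 3 + allyl boronate (sets C3) + methacryloyl chloride; 3 ⇒ 1 + 2.
5. Ring order: carbocycle, then lactone; the only protecting group is the C6 silyl ether.

Assumption: atoms carry germacrane numbers (C6 = lactone carbinol carbon, C12 = lactone carbonyl, C13 = CH2OH); the target is (3S,6R,9S) with a 1(10)Z and a 4E olefin. (S)-TRIP = (S)-3,3'-bis(2,4,6-triisopropylphenyl)-1,1'-binaphthyl-2,2'-diyl hydrogen phosphate; its Si-face sense is taken from the published model for this catalyst class and should be confirmed on 4 (Mosher ester).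

## Route

Step 1
Reactants: 1 (tert-butyldimethylsilyloxy)acetaldehyde; 2 2-(triphenylphosphoranylidene)propanal
Product: 3 (E)-4-[(tert-butyldimethylsilyl)oxy]-2-methylbut-2-enal
Conditions: toluene, 80 °C
Reagents that add atoms: none
Why: Wittig olefination with a formyl-stabilised ylide gives the E-trisubstituted enal (C3–C6 plus the C4 methyl); no stereocentre is formed.

Step 2
Reactants: 3 (E)-4-[(tert-butyldimethylsilyl)oxy]-2-methylbut-2-enal
Product: 4 (2E,4S)-1-[(tert-butyldimethylsilyl)oxy]-3-methylhepta-2,6-dien-4-ol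
Conditions: allylboronic acid pinacol ester (1.3 equiv), (S)-TRIP (5 mol%), 4 Å MS, toluene, −30 °C
Reagents that add atoms: allylboronic acid pinacol ester, C=CCB1OC(C)(C)C(C)(C)O1
Why: Chiral phosphoric acid-catalysed allylboration through a chair transition state; the (S)-catalyst delivers allyl to the Si face of the enal and sets C3 as S.

Step 3
Reactants: 4 (2E,4S)-1-[(tert-butyldimethylsilyl)oxy]-3-methylhepta-2,6-dien-4-ol
Product: 5 (2E,4S)-1-[(tert-butyldimethylsilyl)oxy]-3-methylhepta-2,6-dien-4-yl 2-methylprop-2-enoate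
Conditions: methacryloyl chloride, Et3N, DMAP (cat.), CH2Cl2, 0 °C
Reagents that add atoms: methacryloyl chloride, CC(=C)C(Cl)=O
Why: DMAP-catalysed O-acylation brings in C9, C10 and the C10 methyl; the C3 centre is untouched.

Step 4
Reactants: 5 (2E,4S)-1-[(tert-butyldimethylsilyl)oxy]-3-methylhepta-2,6-dien-4-yl 2-methylprop-2-enoate
Product: 6 (S)-6-[(E)-4-[(tert-butyldimethylsilyl)oxy]but-2-en-2-yl]-3-methyl-5,6-dihydro-2H-pyran-2-one
Conditions: second-generation Grubbs catalyst (5 mol%), toluene (0.01 M), 80 °C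
Reagents that add atoms: none
Why: Ring-closing metathesis of the vinyl group with the methacrylate gives the six-membered lactone, whose ring forces the C1=C10 olefin into the cis (Z) geometry; the hindered trisubstituted allyl silyl ether olefin does not react.

Step 5
Reactants: 6 (S)-6-[(E)-4-[(tert-butyldimethylsilyl)oxy]but-2-en-2-yl]-3-methyl-5,6-dihydro-2H-pyran-2-one
Product: 7 (6S)-6-[(E)-4-[(tert-butyldimethylsilyl)oxy]but-2-en-2-yl]-3-methyl-5,6-dihydro-2H-pyran-2-ol (anomer mixture)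
Conditions: iBu2AlH (1.1 equiv), CH2Cl2, −78 °C; Rochelle salt
Reagents that add atoms: none
Why: Partial reduction of the lactone stops at the lactol because the tetrahedral aluminate is stable at −78 °C; the lactol is a configurationally protected form of the (Z)-enal at C9.

Step 6
Reactants: 7 (6S)-6-[(E)-4-[(tert-butyldimethylsilyl)oxy]but-2-en-2-yl]-3-methyl-5,6-dihydro-2H-pyran-2-ol
Product: 8 (2E,4S,6Z,8S)-1-[(tert-butyldimethylsilyl)oxy]-3,7-dimethylundeca-2,6-dien-10-yne-4,8-diol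
Conditions: allenylboronic acid pinacol ester (2.5 equiv), (S)-TRIP (10 mol%), 4 Å MS, toluene, 0 °C
Reagents that add atoms: allenylboronic acid pinacol ester, C=C=CB1OC(C)(C)C(C)(C)O1
Why: Brønsted acid-catalysed propargylation (SE2' allenylboration) of the open hydroxy-(Z)-enal in equilibrium with 7; Si-face attack under catalyst control sets C9 as S and the Z olefin is kept.

Step 7
Reactants: 8 (2E,4S,6Z,8S)-1-[(tert-butyldimethylsilyl)oxy]-3,7-dimethylundeca-2,6-dien-10-yne-4,8-diol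
Product: 9 (2E,4S,6Z,8S)-1-[(tert-butyldimethylsilyl)oxy]-3,7-dimethylundeca-2,6-dien-10-yne-4,8-diyl diacetate
Conditions: Ac2O, pyridine, DMAP (cat.), CH2Cl2, 23 °C
Reagents that add atoms: acetic anhydride, CC(=O)OC(C)=O
Why: Acetylation of both secondary alcohols installs the two acetates of the target before the C13 hydroxyl exists; stereocentres are untouched.

Step 8
Reactants: 9 (2E,4S,6Z,8S)-1-[(tert-butyldimethylsilyl)oxy]-3,7-dimethylundeca-2,6-dien-10-yne-4,8-diyl diacetate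
Product: 10 methyl (5S,6Z,9S,10E)-5,9-diacetoxy-12-[(tert-butyldimethylsilyl)oxy]-6,10-dimethyldodeca-6,10-dien-2-ynoate
Conditions: PdCl2 (5 mol%), CuCl2 (2.2 equiv), NaOAc (2.2 equiv), CO (1 atm), MeOH, 23 °C
Reagents that add atoms: carbon monoxide, [C-]#[O+]; methanol, CO
Why: Tsuji oxidative alkoxycarbonylation of the terminal alkyne (alkynylpalladium, CO insertion, methanolysis, CuCl2 as reoxidant) adds C12 under buffered conditions that spare the acetates and silyl ether.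

Step 9
Reactants: 10 methyl (5S,6Z,9S,10E)-5,9-diacetoxy-12-[(tert-butyldimethylsilyl)oxy]-6,10-dimethyldodeca-6,10-dien-2-ynoate
Product: 12 methyl (2Z,5S,6Z,9S,10E)-5,9-diacetoxy-12-hydroxy-2-(hydroxymethyl)-3-iodo-6,10-dimethyldodeca-2,6,10-trienoate, via silyl-protected iodo aldol adduct 11 (not isolated)
Conditions: MgI2 (2 equiv), CH2O (monomer, 5 equiv), CH2Cl2, 0 to 23 °C; then THF, 1 M aq HCl, 23 °C
Reagents that add atoms: magnesium diiodide, [Mg+2].[I-].[I-]; formaldehyde, C=O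
Why: Halo-aldol (β-iodo Morita–Baylis–Hillman type) reaction: iodide adds to C7 of the magnesium-activated ynoate and the allenolate is hydroxymethylated at C11 anti to iodine, giving the olefin with iodine cis to the ester as in MgI2 couplings of propiolates; the acidic work-up then cleaves the primary silyl ether.

Step 10
Reactants: 12 methyl (2Z,5S,6Z,9S,10E)-5,9-diacetoxy-12-hydroxy-2-(hydroxymethyl)-3-iodo-6,10-dimethyldodeca-2,6,10-trienoate
Product: 13 methyl (2Z,5S,6Z,9S,10E)-5,9-diacetoxy-2-(hydroxymethyl)-3-iodo-6,10-dimethyl-12-oxododeca-2,6,10-trienoate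
Conditions: MnO2 (20 equiv), CH2Cl2, 23 °C
Reagents that add atoms: none
Why: Chemoselective allylic oxidation: the C6 alcohol on the electron-rich trisubstituted olefin is oxidised to the E-enal, while the C13 hydroxymethyl on the electron-poor iodoacrylate is a poor MnO2 substrate.

Step 11
Reactants: 13 methyl (2Z,5S,6Z,9S,10E)-5,9-diacetoxy-2-(hydroxymethyl)-3-iodo-6,10-dimethyl-12-oxododeca-2,6,10-trienoate
Product: 15 (3S,6R,9S)-3,9-diacetoxy-13-hydroxygermacra-1(10)Z,4E,7(11)-trien-12,6-olide, via ten-membered hydroxy ester 14 (not isolated)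
Conditions: CrCl2 (10 equiv), NiCl2 (0.1 equiv), DMSO–THF 3:1, 0.002 M (slow addition), 25 °C
Reagents that add atoms: none
Why: Nozaki–Hiyama–Kishi macrocyclisation: zerovalent nickel inserts into the activated C7–I bond, the alkenyl group passes to trivalent chromium and adds 1,2 to the C6 enal to close the ten-membered ring, and the chromium alkoxide, cis to the ester, lactonises in the flask; C6 (R) arises from Si-face attack under macrocyclic substrate control by the 3S and 9S acetoxy centres.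

## Compound list

1 | (tert-butyldimethylsilyloxy)acetaldehyde | CC(C)(C)[Si](C)(C)OCC=O | starting material
2 | 2-(triphenylphosphoranylidene)propanal | CC(C=O)=P(c1ccccc1)(c1ccccc1)c1ccccc1 | starting material
3 | (E)-4-[(tert-butyldimethylsilyl)oxy]-2-methylbut-2-enal | CC(C)(C)[Si](C)(C)OC/C=C(\C)C=O | intermediate
4 | (2E,4S)-1-[(tert-butyldimethylsilyl)oxy]-3-methylhepta-2,6-dien-4-ol | CC(C)(C)[Si](C)(C)OC/C=C(\C)[C@@H](O)CC=C | intermediate
5 | (2E,4S)-1-[(tert-butyldimethylsilyl)oxy]-3-methylhepta-2,6-dien-4-yl 2-methylprop-2-enoate | CC(C)(C)[Si](C)(C)OC/C=C(\C)[C@@H](OC(=O)C(C)=C)CC=C | intermediate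
6 | (S)-6-[(E)-4-[(tert-butyldimethylsilyl)oxy]but-2-en-2-yl]-3-methyl-5,6-dihydro-2H-pyran-2-one | CC(C)(C)[Si](C)(C)OC/C=C(\C)[C@@H]1CC=C(C)C(=O)O1 | intermediate
7 | (6S)-6-[(E)-4-[(tert-butyldimethylsilyl)oxy]but-2-en-2-yl]-3-methyl-5,6-dihydro-2H-pyran-2-ol (anomer mixture) | CC(C)(C)[Si](C)(C)OC/C=C(\C)[C@@H]1CC=C(C)C(O)O1 | intermediate
8 | (2E,4S,6Z,8S)-1-[(tert-butyldimethylsilyl)oxy]-3,7-dimethylundeca-2,6-dien-10-yne-4,8-diol | CC(C)(C)[Si](C)(C)OC/C=C(\C)[C@@H](O)C/C=C(/C)[C@@H](O)CC#C | intermediate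
9 | (2E,4S,6Z,8S)-1-[(tert-butyldimethylsilyl)oxy]-3,7-dimethylundeca-2,6-dien-10-yne-4,8-diyl diacetate | CC(C)(C)[Si](C)(C)OC/C=C(\C)[C@@H](OC(C)=O)C/C=C(/C)[C@@H](OC(C)=O)CC#C | intermediate
10 | methyl (5S,6Z,9S,10E)-5,9-diacetoxy-12-[(tert-butyldimethylsilyl)oxy]-6,10-dimethyldodeca-6,10-dien-2-ynoate | CC(C)(C)[Si](C)(C)OC/C=C(\C)[C@@H](OC(C)=O)C/C=C(/C)[C@@H](OC(C)=O)CC#CC(=O)OC | intermediate
11 | methyl (2Z,5S,6Z,9S,10E)-5,9-diacetoxy-12-[(tert-butyldimethylsilyl)oxy]-2-(hydroxymethyl)-3-iodo-6,10-dimethyldodeca-2,6,10-trienoate | CC(C)(C)[Si](C)(C)OC/C=C(\C)[C@@H](OC(C)=O)C/C=C(/C)[C@@H](OC(C)=O)C/C(I)=C(\CO)C(=O)OC | intermediate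
12 | methyl (2Z,5S,6Z,9S,10E)-5,9-diacetoxy-12-hydroxy-2-(hydroxymethyl)-3-iodo-6,10-dimethyldodeca-2,6,10-trienoate | OC/C=C(\C)[C@@H](OC(C)=O)C/C=C(/C)[C@@H](OC(C)=O)C/C(I)=C(\CO)C(=O)OC | intermediate
13 | methyl (2Z,5S,6Z,9S,10E)-5,9-diacetoxy-2-(hydroxymethyl)-3-iodo-6,10-dimethyl-12-oxododeca-2,6,10-trienoate | O=C/C=C(\C)[C@@H](OC(C)=O)C/C=C(/C)[C@@H](OC(C)=O)C/C(I)=C(\CO)C(=O)OC | intermediate
14 | methyl (2Z)-2-[(2R,3E,5S,7Z,9S)-5,9-diacetoxy-2-hydroxy-4,8-dimethylcyclodeca-3,7-dien-1-ylidene]-3-hydroxypropanoate | CC(=O)O[C@H]1C/C(=C(\CO)C(=O)OC)[C@H](O)/C=C(\C)[C@@H](OC(C)=O)C/C=C\1C | intermediate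
15 | (3S,6R,9S)-3,9-diacetoxy-13-hydroxygermacra-1(10)Z,4E,7(11)-trien-12,6-olide (CNP0328753.1) | CC(=O)O[C@H]1CC2=C(CO)C(=O)O[C@@H]2/C=C(\C)[C@@H](OC(C)=O)C/C=C\1C | target

## Step count and risks

Total step count: 11. Longest linear sequence: 11 steps (fully linear from 1 and 2).

Steps most likely to fail:

**Step 11 (macrocyclisation–lactonisation).** The (Z,E)-cyclodecadiene is strained, oligomers can compete even at high dilution, and the C6 configuration rests on substrate control alone. Fallback: build the lactone first by an intermolecular coupling and close the carbocycle last by metathesis at C1=C10. It sets out from 4 (plus commercial methacrolein) and comes back at 15.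
- Acetylation of 4 gives (2E,4S)-1-[(tert-butyldimethylsilyl)oxy]-3-methylhepta-2,6-dien-4-yl acetate F1.
- HF·pyridine gives (2E,4S)-1-hydroxy-3-methylhepta-2,6-dien-4-yl acetate F2, and MnO2 gives (2E,4S)-3-methyl-1-oxohepta-2,6-dien-4-yl acetate F3.
- In parallel, methacrolein is propargylated (allenylboronic acid pinacol ester, (S)-TRIP) to (S)-2-methylhex-1-en-5-yn-3-ol F4 and acetylated to (S)-2-methylhex-1-en-5-yn-3-yl acetate F5.
- PdCl2/CuCl2/CO/MeOH gives methyl (S)-5-acetoxy-6-methylhept-6-en-2-ynoate F6, and MgI2/CH2O gives methyl (2Z,5S)-5-acetoxy-2-(hydroxymethyl)-3-iodo-6-methylhepta-2,6-dienoate F7.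
- Intermolecular CrCl2/NiCl2 coupling of F7 with F3 (a chiral sulfonamide ligand on chromium can be added for reagent control at C6) and in-flask lactonisation give (S)-1-[(R)-2-[(1E,3S)-3-acetoxy-2-methylhexa-1,5-dien-1-yl]-4-(hydroxymethyl)-5-oxo-2,5-dihydrofuran-3-yl]-3-methylbut-3-en-2-yl acetate F8.
- Ring-closing metathesis of F8 with second-generation Hoveyda–Grubbs catalyst at high dilution joins the vinyl and isopropenyl groups, the medium ring favouring the cis olefin, and gives 15.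

**Step 9 (iodo-aldol).** A β-alkyl ynoate is a weak acceptor for iodide, formaldehyde is an unusual partner, the iodine-cis-to-ester geometry is argued by analogy only, and the allylic acetates must survive the Lewis acid. Fallback: set the tetrasubstituted olefin by hydroxyl-directed anti-carbomagnesiation instead of conjugate addition. It sets out from 8 and comes back at 11, which is then desilylated to 12 with aqueous HCl as in step 9.
- n-BuLi (3.2 equiv) and paraformaldehyde convert 8 into (2E,4S,6Z,8S)-1-[(tert-butyldimethylsilyl)oxy]-3,7-dimethyldodeca-2,6-dien-10-yne-4,8,12-triol F9.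
- iPrO(Me)2SiCH2MgCl (6 equiv) with CuI (0.2 equiv) adds anti across the propargylic alkyne through the magnesium chelate; I2 then gives (2E,4S,6Z,8S,10E)-1-[(tert-butyldimethylsilyl)oxy]-10-iodo-11-{[isopropoxy(dimethyl)silyl]methyl}-3,7-dimethyldodeca-2,6,10-triene-4,8,12-triol F10, with iodine cis to the directing CH2OH by construction.
- TEMPO/PhI(OAc)2 oxidises only the primary allylic alcohol to the corresponding 12-aldehyde F11.
- NaClO2/NaH2PO4/2-methyl-2-butene gives the 12-carboxylic acid F12, and Me3SiCHN2 gives the methyl ester F13.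
- Ac2O/pyridine gives the 4,8-diacetate F14.
- Tamao oxidation (KF, KHCO3, H2O2) turns the CH2Si group into the C13 hydroxymethyl and delivers 11.

**Step 6 (propargylation of the lactol).** Little free aldehyde is present, the lactol hydroxyl can bind the boronate or the acid, and catalyst control may be eroded. Fallback: unmask the (Z)-enal as a free aldehyde with C3 already acetylated. It sets out from 6 and comes back at 9.
- MeNH(OMe)·HCl/Me3Al opens 6 to (2Z,5S,6E)-8-[(tert-butyldimethylsilyl)oxy]-5-hydroxy-N-methoxy-N,2,6-trimethylocta-2,6-dienamide F15, which is acetylated at once to (2Z,5S,6E)-5-acetoxy-8-[(tert-butyldimethylsilyl)oxy]-N-methoxy-N,2,6-trimethylocta-2,6-dienamide F16.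
- Cp2Zr(H)Cl reduces the amide in the presence of the acetate to (2Z,5S,6E)-5-acetoxy-8-[(tert-butyldimethylsilyl)oxy]-2,6-dimethylocta-2,6-dienal F17.
- Propargylation of this free aldehyde (allenylboronic acid pinacol ester, (S)-TRIP, −30 °C) gives (2E,4S,6Z,8S)-1-[(tert-butyldimethylsilyl)oxy]-8-hydroxy-3,7-dimethylundeca-2,6-dien-10-yn-4-yl acetate F18, and Ac2O/pyridine gives 9.

Further compounds

F1 | step 11 | (2E,4S)-1-[(tert-butyldimethylsilyl)oxy]-3-methylhepta-2,6-dien-4-yl acetate | CC(C)(C)[Si](C)(C)OC/C=C(\C)[C@@H](OC(C)=O)CC=C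
F2 | step 11 | (2E,4S)-1-hydroxy-3-methylhepta-2,6-dien-4-yl acetate | OC/C=C(\C)[C@@H](OC(C)=O)CC=C
F3 | step 11 | (2E,4S)-3-methyl-1-oxohepta-2,6-dien-4-yl acetate | O=C/C=C(\C)[C@@H](OC(C)=O)CC=C
F4 | step 11 | (S)-2-methylhex-1-en-5-yn-3-ol | C=C(C)[C@@H](O)CC#C
F5 | step 11 | (S)-2-methylhex-1-en-5-yn-3-yl acetate | C=C(C)[C@@H](OC(C)=O)CC#C
F6 | step 11 | methyl (S)-5-acetoxy-6-methylhept-6-en-2-ynoate | C=C(C)[C@@H](OC(C)=O)CC#CC(=O)OC
F7 | step 11 | methyl (2Z,5S)-5-acetoxy-2-(hydroxymethyl)-3-iodo-6-methylhepta-2,6-dienoate | C=C(C)[C@@H](OC(C)=O)C/C(I)=C(\CO)C(=O)OC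
F8 | step 11 | (S)-1-[(R)-2-[(1E,3S)-3-acetoxy-2-methylhexa-1,5-dien-1-yl]-4-(hydroxymethyl)-5-oxo-2,5-dihydrofuran-3-yl]-3-methylbut-3-en-2-yl acetate | CC(=O)O[C@H](C(C)=C)CC1=C(CO)C(=O)O[C@@H]1/C=C(\C)[C@@H](OC(C)=O)CC=C
F9 | step 9 | (2E,4S,6Z,8S)-1-[(tert-butyldimethylsilyl)oxy]-3,7-dimethyldodeca-2,6-dien-10-yne-4,8,12-triol | CC(C)(C)[Si](C)(C)OC/C=C(\C)[C@@H](O)C/C=C(/C)[C@@H](O)CC#CCO
F10 | step 9 | (2E,4S,6Z,8S,10E)-1-[(tert-butyldimethylsilyl)oxy]-10-iodo-11-{[isopropoxy(dimethyl)silyl]methyl}-3,7-dimethyldodeca-2,6,10-triene-4,8,12-triol | CC(C)(C)[Si](C)(C)OC/C=C(\C)[C@@H](O)C/C=C(/C)[C@@H](O)C/C(I)=C(\C[Si](C)(C)OC(C)C)CO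
F11 | step 9 | (2E,5S,6Z,9S,10E)-12-[(tert-butyldimethylsilyl)oxy]-5,9-dihydroxy-3-iodo-2-{[isopropoxy(dimethyl)silyl]methyl}-6,10-dimethyldodeca-2,6,10-trienal | CC(C)(C)[Si](C)(C)OC/C=C(\C)[C@@H](O)C/C=C(/C)[C@@H](O)C/C(I)=C(\C[Si](C)(C)OC(C)C)C=O
F12 | step 9 | (2E,5S,6Z,9S,10E)-12-[(tert-butyldimethylsilyl)oxy]-5,9-dihydroxy-3-iodo-2-{[isopropoxy(dimethyl)silyl]methyl}-6,10-dimethyldodeca-2,6,10-trienoic acid | CC(C)(C)[Si](C)(C)OC/C=C(\C)[C@@H](O)C/C=C(/C)[C@@H](O)C/C(I)=C(\C[Si](C)(C)OC(C)C)C(O)=O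
F13 | step 9 | methyl (2E,5S,6Z,9S,10E)-12-[(tert-butyldimethylsilyl)oxy]-5,9-dihydroxy-3-iodo-2-{[isopropoxy(dimethyl)silyl]methyl}-6,10-dimethyldodeca-2,6,10-trienoate | CC(C)(C)[Si](C)(C)OC/C=C(\C)[C@@H](O)C/C=C(/C)[C@@H](O)C/C(I)=C(\C[Si](C)(C)OC(C)C)C(=O)OC
F14 | step 9 | methyl (2E,5S,6Z,9S,10E)-5,9-diacetoxy-12-[(tert-butyldimethylsilyl)oxy]-3-iodo-2-{[isopropoxy(dimethyl)silyl]methyl}-6,10-dimethyldodeca-2,6,10-trienoate | CC(C)(C)[Si](C)(C)OC/C=C(\C)[C@@H](OC(C)=O)C/C=C(/C)[C@@H](OC(C)=O)C/C(I)=C(\C[Si](C)(C)OC(C)C)C(=O)OC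
F15 | step 6 | (2Z,5S,6E)-8-[(tert-butyldimethylsilyl)oxy]-5-hydroxy-N-methoxy-N,2,6-trimethylocta-2,6-dienamide | CC(C)(C)[Si](C)(C)OC/C=C(\C)[C@@H](O)C/C=C(/C)C(=O)N(C)OC
F16 | step 6 | (2Z,5S,6E)-5-acetoxy-8-[(tert-butyldimethylsilyl)oxy]-N-methoxy-N,2,6-trimethylocta-2,6-dienamide | CC(C)(C)[Si](C)(C)OC/C=C(\C)[C@@H](OC(C)=O)C/C=C(/C)C(=O)N(C)OC
F17 | step 6 | (2Z,5S,6E)-5-acetoxy-8-[(tert-butyldimethylsilyl)oxy]-2,6-dimethylocta-2,6-dienal | CC(C)(C)[Si](C)(C)OC/C=C(\C)[C@@H](OC(C)=O)C/C=C(/C)C=O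
F18 | step 6 | (2E,4S,6Z,8S)-1-[(tert-butyldimethylsilyl)oxy]-8-hydroxy-3,7-dimethylundeca-2,6-dien-10-yn-4-yl acetate | CC(C)(C)[Si](C)(C)OC/C=C(\C)[C@@H](OC(C)=O)C/C=C(/C)[C@@H](O)CC#C
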